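**Strategy.** The 2-methoxy-5-aryloxy-6-alkyl-1,4-benzoquinone ring is cut through both of its C=C bonds, C2(OMe)=C3H and C5(OAr)=C6(alkyl), into two three-carbon 1,2-dicarbonyl units. The feature used is that each of these double bonds joins an oxygen-bearing carbon (a former enolisable O–CH2) to a former carbonyl carbon. The key step is a crossed, intramolecular von Pechmann-type double aldol condensation that closes the quinone and the 18-membered macrocycle in one operation. Its precursor is an open-chain diaryl ether–bibenzyl carrying an aryloxymethyl glyoxal (ArO–CH2–CO–CHO) on the meta-phenylene ring and a methoxymethyl 1,2-dione (MeOCH2–CO–CO–CH2CH2Ar) on the para-phenylene ring, both unveiled together by one oxidation of a tetraol.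

Key step: step 10

Assumption: compounds 5–13 are carried as E/Z or diastereomer mixtures (racemic). Every stereogenic element in them is erased in steps 7 and 9, and the target has no stereocentre.

Quinone numbering used below: C1(=O) lies between C2(OMe) and C6(CH2CH2Ar); C3 is CH; C4 is the second C=O; C5 carries the aryloxy group.

**Step 1**
Reactants: 1 3,4-dihydroxybenzaldehyde
Product: 2 3-hydroxy-4-(methoxymethoxy)benzaldehyde
Conditions: MOMCl (1.05 equiv), K2CO3, acetone, 0 °C to rt
Reagents that add atoms: chloromethyl methyl ether (MOMCl), COCCl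
Why: Williamson etherification under mild base should alkylate the 4-OH selectively, because it is para to the formyl group and therefore the more acidic of the two phenols.

**Step 2**
Reactants: 3 1-bromo-4-(but-3-en-1-yl)benzene; 4 allyl methyl ether (5 equiv)
Product: 5 1-bromo-4-[(3E)-5-methoxypent-3-en-1-yl]benzene (E major, Z carried along)
Conditions: Grubbs II (3 mol %), CH2Cl2, 40 °C
Reagents that add atoms: none
Why: Olefin cross-metathesis of two terminal type-I alkenes is driven to the cross product by the excess of the volatile ether and loss of ethene; the alkene geometry is irrelevant because both alkene carbons later become carbonyl carbons.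

**Step 3**
Reactants: 2 3-hydroxy-4-(methoxymethoxy)benzaldehyde; 5 1-bromo-4-[(3E)-5-methoxypent-3-en-1-yl]benzene
Product: 6 3-{4-[(3E)-5-methoxypent-3-en-1-yl]phenoxy}-4-(methoxymethoxy)benzaldehyde
Conditions: CuI (10 mol %), picolinic acid (20 mol %), K3PO4, DMSO, 90 °C
Reagents that add atoms: none
Why: Ligand-accelerated Ullmann diaryl ether synthesis should couple the ortho-alkoxy phenoxide with the unactivated aryl bromide while tolerating the aldehyde, the MOM acetal and the isolated alkene.

**Step 4**
Reactants: 6 3-{4-[(3E)-5-methoxypent-3-en-1-yl]phenoxy}-4-(methoxymethoxy)benzaldehyde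
Product: 7 3-[4-(3,4-dihydroxy-5-methoxypentyl)phenoxy]-4-(methoxymethoxy)benzaldehyde (racemic diol mixture)
Conditions: K2OsO4·2H2O (2 mol %), NMO (1.5 equiv), acetone/H2O 4:1, rt
Reagents that add atoms: N-methylmorpholine N-oxide, C[N+]1([O-])CCOCC1; water, O
Why: Upjohn dihydroxylation should convert the only alkene into the vicinal diol by syn addition and leave the aldehyde and aryl ethers untouched; the diol configuration is inconsequential.

**Step 5**
Reactants: 8 1-(benzyloxy)-3-(bromomethyl)benzene
Product: 9 [3-(benzyloxy)benzyl]triphenylphosphonium bromide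
Conditions: PPh3, toluene, reflux
Reagents that add atoms: triphenylphosphine, c1ccc(cc1)P(c1ccccc1)c1ccccc1
Why: SN2 quaternisation of the benzylic bromide by triphenylphosphine gives the Wittig salt.

**Step 6**
Reactants: 7 3-[4-(3,4-dihydroxy-5-methoxypentyl)phenoxy]-4-(methoxymethoxy)benzaldehyde; 9 [3-(benzyloxy)benzyl]triphenylphosphonium bromide
Product: 10 5-[4-(5-{2-[3-(benzyloxy)phenyl]ethenyl}-2-(methoxymethoxy)phenoxy)phenyl]-1-methoxypentane-2,3-diol (E/Z mixture)
Conditions: K2CO3, 18-crown-6 (cat.), CH2Cl2, reflux
Reagents that add atoms: none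
Why: Wittig olefination with the semi-stabilised benzylic ylide under solid–liquid phase-transfer conditions should tolerate the free diol, and both alkene isomers are hydrogenated in the next step.

**Step 7**
Reactants: 10 stilbene diol
Product: 11 5-[4-(5-[2-(3-hydroxyphenyl)ethyl]-2-(methoxymethoxy)phenoxy)phenyl]-1-methoxypentane-2,3-diol
Conditions: H2 (1 atm), 10% Pd/C, EtOAc/MeOH, rt
Reagents that add atoms: none
Why: Heterogeneous hydrogenation should saturate the stilbene to the bibenzyl bridge and hydrogenolyse the benzyl ether in the same operation, while the MOM acetal, the diaryl ether and the aliphatic diol are inert.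

**Step 8**
Reactants: 11 phenol diol; 12 glycidol (racemic, 1.5 equiv)
Product: 13 3-{3-[2-(3-[4-(3,4-dihydroxy-5-methoxypentyl)phenoxy]-4-(methoxymethoxy)phenyl)ethyl]phenoxy}propane-1,2-diol (tetraol)
Conditions: K2CO3 (0.2 equiv), EtOH, 80 °C
Reagents that add atoms: none
Why: Base-catalysed opening of the epoxide at its terminal carbon by the phenoxide, the only nucleophile ionised under these conditions, installs C5, C4 and C3 of the future quinone as a glycerol ether.

**Step 9**
Reactants: 13 tetraol
Product: 14 3-{3-[2-(3-[4-(5-methoxy-3,4-dioxopentyl)phenoxy]-4-(methoxymethoxy)phenyl)ethyl]phenoxy}-2-oxopropanal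
Conditions: IBX (8 equiv), DMSO, 25 °C; aqueous work-up, used at once in dilute solution
Reagents that add atoms: none
Why: IBX oxidises 1,2-diols to 1,2-dicarbonyl compounds without glycol cleavage, so one operation should turn the internal diol into the 1,2-dione and the terminal diol into the ketoaldehyde while the MOM acetal and aryl ethers stay intact.

**Step 10**
Reactants: 14 ketoaldehyde–dione
Product: 17 MOM-protected macrocyclic quinone, via macrocyclic mono-aldol adduct 15 (not isolated), via bicyclic bis-aldol diol 16 (not isolated)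
Conditions: DBU (0.5 equiv), 4 Å MS, MeCN, 25 °C, 14 added by syringe pump over 12 h to 1 mM; then AcOH
Reagents that add atoms: none
Why: DBU enolises the 1,2-dione of 14 toward its methoxy-bearing CH2 (C2) and this enolate adds to the glyoxal aldehyde (C3) to close a 22-membered ring (15); the aryloxymethyl ketone then enolises at C5 and adds to the dione carbonyl C6 in a transannular aldol (16), and two E1cB dehydrations, driven by formation of the cross-conjugated quinone, create the C2=C3 and C5=C6 double bonds. The closest known reaction type is the von Pechmann base-induced double aldol condensation of 1,2-diketones to p-benzoquinones (biacetyl to 2,5-dimethylbenzoquinone), here run in crossed and intramolecular form. The macrocycle closes by exo-trig addition to the aldehyde under high dilution, and the six-membered ring by a 6-(enolexo)-exo-trig aldol that contracts the 22-membered ring to the 18-membered one. No stereocentre survives, since the two carbinol centres and the two CH(OR) centres of 16 all become sp2 carbons. The step needs (i) cyclisation over oligomerisation, secured by slow addition at 1 mM, (ii) enolisation at the two O-substituted methylenes and not at the CH2 of the ethylene tether, secured by their higher acidity next to a 1,2-dicarbonyl unit and an inductively withdrawing oxygen, (iii) attack on the aldehyde first, secured by its being the most electrophilic carbonyl, and (iv) six- over five-membered closure, secured because the aldol additions are reversible while only the six-membered adduct can lose two molecules of water to the quinone.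

**Step 11**
Reactants: 17 MOM-protected macrocyclic quinone
Product: 18 target quinone (CNP0332646.0)
Conditions: TFA/CH2Cl2 1:4, 0 °C to rt; aqueous work-up
Reagents that add atoms: none
Why: Acid-mediated cleavage of the aryl methoxymethyl acetal via its oxocarbenium ion in a non-nucleophilic medium should free the phenol and leave the methoxy- and aryloxy-substituted (vinylogous ester) quinone intact.

**Compound list**

1 | 3,4-dihydroxybenzaldehyde | O=Cc1ccc(O)c(O)c1 | starting material
2 | 3-hydroxy-4-(methoxymethoxy)benzaldehyde | O=Cc1ccc(OCOC)c(O)c1 | intermediate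
3 | 1-bromo-4-(but-3-en-1-yl)benzene | C=CCCc1ccc(Br)cc1 | starting material
4 | allyl methyl ether (3-methoxyprop-1-ene) | C=CCOC | starting material
5 | 1-bromo-4-[(3E)-5-methoxypent-3-en-1-yl]benzene | COC/C=C/CCc1ccc(Br)cc1 | intermediate
6 | 3-{4-[(3E)-5-methoxypent-3-en-1-yl]phenoxy}-4-(methoxymethoxy)benzaldehyde | O=Cc1ccc(OCOC)c(Oc2ccc(CC/C=C/COC)cc2)c1 | intermediate
7 | 3-[4-(3,4-dihydroxy-5-methoxypentyl)phenoxy]-4-(methoxymethoxy)benzaldehyde (diol mixture) | O=Cc1ccc(OCOC)c(Oc2ccc(CCC(O)C(O)COC)cc2)c1 | intermediate
8 | 1-(benzyloxy)-3-(bromomethyl)benzene | BrCc1cccc(OCc2ccccc2)c1 | starting material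
9 | [3-(benzyloxy)benzyl]triphenylphosphonium bromide | [Br-].c1ccc(COc2cccc(C[P+](c3ccccc3)(c3ccccc3)c3ccccc3)c2)cc1 | intermediate
10 | 5-[4-(5-{2-[3-(benzyloxy)phenyl]ethenyl}-2-(methoxymethoxy)phenoxy)phenyl]-1-methoxypentane-2,3-diol (E/Z mixture) | COCOc1ccc(C=Cc2cccc(OCc3ccccc3)c2)cc1Oc1ccc(CCC(O)C(O)COC)cc1 | intermediate
11 | 5-[4-(5-[2-(3-hydroxyphenyl)ethyl]-2-(methoxymethoxy)phenoxy)phenyl]-1-methoxypentane-2,3-diol | COCOc1ccc(CCc2cccc(O)c2)cc1Oc1ccc(CCC(O)C(O)COC)cc1 | intermediate
12 | glycidol (racemic oxiran-2-ylmethanol) | OCC1CO1 | starting material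
13 | 3-{3-[2-(3-[4-(3,4-dihydroxy-5-methoxypentyl)phenoxy]-4-(methoxymethoxy)phenyl)ethyl]phenoxy}propane-1,2-diol | COCOc1ccc(CCc2cccc(OCC(O)CO)c2)cc1Oc1ccc(CCC(O)C(O)COC)cc1 | intermediate
14 | 3-{3-[2-(3-[4-(5-methoxy-3,4-dioxopentyl)phenoxy]-4-(methoxymethoxy)phenyl)ethyl]phenoxy}-2-oxopropanal | COCOc1ccc(CCc2cccc(OCC(=O)C=O)c2)cc1Oc1ccc(CCC(=O)C(=O)COC)cc1 | intermediate
15 | 22-membered macrocyclic mono-aldol adduct (C2–C3 bond formed; β-hydroxy trione) | COCOc1ccc2cc1Oc1ccc(cc1)CCC(=O)C(=O)C(OC)C(O)C(=O)COc1cccc(c1)CC2 | intermediate (not isolated)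
16 | bicyclic bis-aldol adduct (2,5-dihydroxycyclohexane-1,4-dione fused into the 18-membered ring) | COCOc1ccc2cc1Oc1ccc(cc1)CCC1(O)C(Oc3cccc(c3)CC2)C(=O)C(O)C(OC)C1=O | intermediate (not isolated)
17 | MOM ether of the target: macrocyclic 2-methoxy-5-aryloxy-6-alkyl-1,4-benzoquinone with OCH2OCH3 on the trisubstituted ring | COCOc1ccc2cc1Oc1ccc(cc1)CCC1=C(Oc3cccc(c3)CC2)C(=O)C=C(OC)C1=O | intermediate
18 | target macrocyclic quinone with free phenol (CNP0332646.0) | COC1=CC(=O)C2=C(CCc3ccc(cc3)Oc3cc(ccc3O)CCc3cccc(c3)O2)C1=O | target

**Totals.** 11 steps in all; longest linear sequence 9 steps (1 → 2 → 6 → 7 → 10 → 11 → 13 → 14 → 17 → 18).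

**Steps most likely to fail**

1. Step 10. Oligomerisation may outrun the 22-membered ring closure; enolisation may occur at the tether CH2 or the second aldol may close a five-membered ring; base may also degrade the glyoxal by hydride shift to an α-hydroxy acid. Fallback (sets out from 2, comes back at 17): the quinone is made by oxidation of a preformed arene and the macrocycle is closed by carbonyl coupling. Commercial 6-bromo-2-hydroxy-3-methoxybenzaldehyde is benzylated (BnBr, K2CO3, DMF) to 2-(benzyloxy)-6-bromo-3-methoxybenzaldehyde F1. Ullmann coupling with 3-hydroxybenzyl alcohol (CuI, picolinic acid, K3PO4, DMSO) should give 2-(benzyloxy)-6-[3-(hydroxymethyl)phenoxy]-3-methoxybenzaldehyde F2. Wittig reaction with commercial (4-bromobenzyl)triphenylphosphonium bromide gives the bromostilbene alcohol F3, and a second Ullmann coupling, now with 2, gives the hydroxymethyl aldehyde F4. MnO2 oxidation gives the dialdehyde F5, and intramolecular McMurry coupling (TiCl3(DME)1.5, Zn–Cu, DME, high dilution) should close the macrocyclic bis-stilbene F6. H2, Pd/C saturates both bridges and removes the benzyl group to give the macrocyclic 2-alkyl-6-methoxyphenol F7. Its free para position allows Teuber oxidation with Fremy's salt to 17.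

2. Step 9. The fourfold oxidation may stop at hydroxy carbonyl stages or cleave a glycol, and the tetracarbonyl product may oligomerise through hydrates and hemiacetals on concentration. Fallback (sets out from 11, comes back at 18): the aldehyde is delivered masked instead of by oxidation. Phenol 11 is alkylated with 3-bromo-1,1-dimethoxypropan-2-one (K2CO3, acetone) to the keto acetal diol F8. Swern oxidation (TFAA, DMSO, Et3N) of the single internal diol gives the keto acetal dione F9. Aqueous TFA then hydrolyses the dimethyl acetal and the MOM ether to the free-phenol ketoaldehyde–dione F10. F10 is submitted to the conditions of step 10 and should give 18 directly.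

3. Step 11. Acid may promote loss of the aryloxy group from the quinone (ring-opening trans-etherification), or the released formaldehyde equivalent may attack the electron-rich phenol ring. Fallback (sets out from 17, comes back at 18): the quinone is protected by reduction during deprotection. Na2S2O4 (EtOAc/H2O) reduces 17 to the MOM-protected hydroquinone F11. HCl in MeOH removes the MOM group to give the hydroquinone phenol F12. Ag2O in Et2O (or air) reoxidises the hydroquinone selectively to 18.

**Further compounds**

F1 | step 10 | 2-(benzyloxy)-6-bromo-3-methoxybenzaldehyde | COc1ccc(Br)c(C=O)c1OCc1ccccc1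
F2 | step 10 | 2-(benzyloxy)-6-[3-(hydroxymethyl)phenoxy]-3-methoxybenzaldehyde | COc1ccc(Oc2cccc(CO)c2)c(C=O)c1OCc1ccccc1
F3 | step 10 | {3-[3-(benzyloxy)-2-[2-(4-bromophenyl)ethenyl]-4-methoxyphenoxy]phenyl}methanol (bromostilbene alcohol) | COc1ccc(Oc2cccc(CO)c2)c(C=Cc2ccc(Br)cc2)c1OCc1ccccc1
F4 | step 10 | hydroxymethyl aldehyde (diaryl ether from F3 and 2) | COc1ccc(Oc2cccc(CO)c2)c(C=Cc2ccc(Oc3cc(C=O)ccc3OCOC)cc2)c1OCc1ccccc1
F5 | step 10 | dialdehyde | COc1ccc(Oc2cccc(C=O)c2)c(C=Cc2ccc(Oc3cc(C=O)ccc3OCOC)cc2)c1OCc1ccccc1
F6 | step 10 | macrocyclic bis-stilbene (benzyl and MOM protected) | COCOc1ccc2cc1Oc1ccc(cc1)C=Cc1c(OCc3ccccc3)c(OC)ccc1Oc1cccc(c1)C=C2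
F7 | step 10 | macrocyclic 2-alkyl-6-methoxyphenol (MOM protected) | COCOc1ccc2cc1Oc1ccc(cc1)CCc1c(O)c(OC)ccc1Oc1cccc(c1)CC2
F8 | step 9 | keto acetal diol | COCOc1ccc(CCc2cccc(OCC(=O)C(OC)OC)c2)cc1Oc1ccc(CCC(O)C(O)COC)cc1
F9 | step 9 | keto acetal dione | COCOc1ccc(CCc2cccc(OCC(=O)C(OC)OC)c2)cc1Oc1ccc(CCC(=O)C(=O)COC)cc1
F10 | step 9 | free-phenol ketoaldehyde–dione | Oc1ccc(CCc2cccc(OCC(=O)C=O)c2)cc1Oc1ccc(CCC(=O)C(=O)COC)cc1
F11 | step 11 | MOM-protected macrocyclic hydroquinone | COCOc1ccc2cc1Oc1ccc(cc1)CCc1c(O)c(OC)cc(O)c1Oc1cccc(c1)CC2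
F12 | step 11 | macrocyclic hydroquinone phenol | Oc1ccc2cc1Oc1ccc(cc1)CCc1c(O)c(OC)cc(O)c1Oc1cccc(c1)CC2
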